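## Analysis of the target

Target 20 is a flavonol, 3,7-dihydroxy-2-[3,4-dihydroxy-2-(3-methylbut-2-en-1-yl)phenyl]-6-methyl-4H-chromen-4-one. Ring A (the benzo ring) carries a methyl group at C6 and a hydroxyl at C7. Ring C is the pyranone with the C3 hydroxyl beside the C4 carbonyl. Ring B, on C2, is a 3',4'-dihydroxyphenyl group with a prenyl chain at C2'. There is no stereocentre, and the prenyl double bond has no geometric isomers. The sensitive groups are three. The prenyl alkene lies ortho to the 3'-hydroxyl and closes to a 2,2-dimethylchroman in strong acid or to a chromene with dehydrogenating oxidants. The catechol is air-sensitive, and the 3-hydroxy-4-ketone chelates metals and is degraded by prolonged alkaline oxidation. Rings A and C follow from classical flavonoid chemistry. The hard part is ring B: four contiguous substituents (C1' carbon, C2' prenyl, C3' OH, C4' OH), with the prenyl group wedged between a carbon substituent and an oxygen, where electrophilic prenylation of a catechol does not go selectively. The strategy rests on the adjacent C3' and C4' oxygens. They map onto the ring oxygen and a 3-alkoxy group of a furan, whose four carbons become C3', C4', C5' and C6', while the two alkyne carbons of a prenyl-bearing ynoate become C2' and C1'.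

## Retrosynthetic reasoning

**20 ⇒ 19 (three protecting-group O–C bonds).** The last step is only the removal of methoxymethyl acetals from O7, O3' and O4'. These ethers survive all the basic, reductive and oxidative steps before it. They leave in dilute methanolic acid, which is too weak to protonate the prenyl alkene. The C3 hydroxyl needs no protection because it is made one step earlier.

**19 ⇒ 17 ⇒ 13 + 16 (O1–C2 with C3–O, then C2–C3).** Ring C is opened to the 2'-hydroxychalcone 17. Forward, an Algar–Flynn–Oyamada oxidative cyclisation forms O1–C2 and installs the C3 hydroxyl in one operation. Chalcone 17 is cut at its enone double bond into aldehyde 13 and methyl ketone 16 (Claisen–Schmidt condensation). An acyl-transfer construction of ring C was not used. It would need either a ring A ketone already oxygenated on its acetyl carbon, which is not readily available and tends to close to a five-membered furanone with base, or a separate C3 oxidation of a finished flavone beside the prenyl group. The forward reaction must favour six-membered closure at the β-carbon; the unsubstituted C5 of ring A and the electron-rich ring B both help.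

**16 ⇒ 15 ⇒ 14 (O-acetal, then the aryl–acetyl bond).** The acetal on O4 of 16 is removed to give 15; forward, only that hydroxyl reacts because the other is hydrogen-bonded to the carbonyl. The acetyl group of 15 is cut off to give 14. Forward, acylation goes to the ring position para to one hydroxyl and ortho to the other.

**13 ⇒ 12 ⇒ 11 ⇒ 10 ⇒ 9 ⇒ 8 (oxidation level and protecting groups).** Aldehyde 13 comes from ester 11 through alcohol 12, a two-step sequence chosen over a direct partial reduction for reliability. In 8 the two oxygens are differentiated (free 3-OH, 4-methoxybenzyl ether on O4) because of how ring B is made. They are unified by capping the phenol (9), oxidative removal of the benzyl-type ether (10) and a second acetalisation (11). The phenol beside the prenyl group must be capped before the oxidant is used.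

**8 ⇒ 3 + 6 (C2'–C3' and C1'–C6').** Ring B is cut into the 3-alkoxyfuran 3 and the ynoate 6. These are the two bonds that a [4+2] cycloaddition forms, and cutting here creates the whole 1,2,3,4-substitution pattern at once. Forward, the cycloaddition must place furan C2 on the prenyl-bearing alkyne carbon, and the oxygen bridge must open so that its oxygen stays on that same carbon as the 3'-hydroxyl. The furan oxygen substituent has to come from an alcohol by C–O coupling, so an acetal cannot be used there. A 4-methoxybenzyl ether tolerates heat and weak acid and can later be removed without acid.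

**3 ⇒ 1 + 2 and 6 ⇒ 4 + 5.** The furan ether is cut at its aryl C–O bond (copper-catalysed etherification of 1 with 2). The ynoate is cut at its propargylic C–C bond (copper acetylide of 4 alkylated by 5). Both precursors are then one step from commercial materials, so the risk of the route sits in the cycloaddition.

## Alternatives that were turned down

**Alternative 1:** Ring C is cut between C3 and C4. The precursor is dialdehyde A1, in which the ring A salicylaldehyde oxygen carries a CH(CHO) unit bearing ring B. A carbene generated from a 1,2,4-triazolium salt adds to the aromatic aldehyde, and the acyl anion equivalent attacks the aliphatic aldehyde (intramolecular crossed benzoin). This closes the dihydropyranone A2 with the C4 ketone and C3 hydroxyl in place.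
- For: the closure is catalytic, nearly neutral and needs no peroxide, and the C3 oxygen comes from a carbonyl group. On the mildness of ring C closure it is stronger than the alkaline peroxide cyclisation used here.
- Against: A1 contains an α-aryl-α-aryloxy acetaldehyde whose α-hydrogen is benzylic and flanked by oxygen and carbonyl, so it enolises, oxidises and self-condenses easily and needs several steps to make.
- Against: A2 is a diastereomer mixture one oxidation level too low, so a further C2–C3 dehydrogenation that spares the prenyl group is required.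
- Comparison: the key step addresses ring C, for which good solutions exist, and leaves the contiguous substitution of ring B unsolved. The chosen plan spends its key step on ring B and closes ring C in two classical steps that give the flavonol oxidation level directly.

**Alternative 2:** Ring B is again made by a [4+2] reaction, but along C1'–C2' and C5'–C6'. The 2,3-bis(silyloxy)diene A3 adds to methyl propiolate 4, and the 1,4-cyclohexadiene is dehydrogenated with DDQ to benzoate A4.
- For: an all-carbon Diels–Alder reaction does not revert, and terminal propiolate 4 is a better dienophile than the β-alkylated ynoate 6. On dienophile reactivity this alternative is stronger. Both catechol oxygens also arrive under one protecting group.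
- Against: the two silyloxy groups sit on neighbouring diene carbons and polarise the termini in opposite senses. Orientation then rests on the weak effect of the terminal alkyl group, at the more hindered end.
- Against: A3 must be a single (3Z) enol silane to reach the s-cis form, and its diketone precursor needs its own synthesis.
- Against: aromatisation needs a stoichiometric quinone beside the doubly activated prenyl CH2 and two enol silanes. The silyl ethers would not survive the basic ring C chemistry and would have to be exchanged too.
- Comparison: the chosen furan is a locked s-cis diene with one strong donor, so the orientation is clear and the aromatisation is redox-neutral. The price is a less reactive dienophile and a protecting-group exchange.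

**Alternative 3:** Ring C is cut between C4 and C4a. The (Z)-β-aryloxyacrylate A5 undergoes bromine–magnesium exchange with iPrMgCl·LiCl, and the arylmagnesium attacks the ester carbonyl to give flavone A6.
- For: it is convergent, runs cold and uses neither acid nor oxidant, so the prenyl group is untouched. In convergence and mildness it is stronger than the aldol and peroxide sequence used here.
- Against: A6 lacks the C3 oxygen, so a separate C3 hydroxylation is needed, and epoxidation-based methods would attack the prenyl alkene.
- Against: exchange on a donor-substituted aryl bromide is slow, and the ester can be attacked by the Grignard reagent itself.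
- Against: only the (Z) isomer of A5 can cyclise, and A5 needs a ring B arylpropiolate that costs further steps. Ring B itself is again not addressed.
- Comparison: the chosen route makes the C3 hydroxyl together with ring C and solves ring B in one step from two simple partners.

Key step: step 3

## Route

Remark on the chemistry: cycloadduct 7 and dihydroflavonol 18 are transient racemates whose stereocentres vanish on aromatisation, so no stereocontrol is needed; 4-methylresorcinol 14 is taken as the commercial source of ring A.

Step 1
Reactants: 1 3-bromofuran; 2 (4-methoxyphenyl)methanol (4-methoxybenzyl alcohol)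
Product: 3 3-[(4-methoxyphenyl)methoxy]furan
Conditions: CuI (10 mol %), 3,4,7,8-tetramethyl-1,10-phenanthroline (20 mol %), Cs2CO3, toluene, 100 °C, sealed tube, argon; 1 in excess
Reagents that add atoms: none
Why: Ullmann-type C–O coupling of a primary alcohol with a heteroaryl bromide under CuI/phenanthroline catalysis. The excess of volatile 1 is removed by evaporation, and the acid-sensitive enol-ether-like product should be purified on base-washed silica.

Step 2
Reactants: 4 methyl propiolate; 5 1-bromo-3-methylbut-2-ene (prenyl bromide)
Product: 6 methyl 6-methylhept-5-en-2-ynoate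
Conditions: CuI (10 mol %), K2CO3, DMF, rt
Reagents that add atoms: none
Why: Copper-catalysed allylation of a terminal alkyne: the copper acetylide formed from the acidic propiolate C–H is alkylated by the allylic bromide, mainly at the unhindered primary carbon. Carbonate at room temperature should be too weak to isomerise the skipped enynoate to an allene.

Step 3
Reactants: 3 3-[(4-methoxyphenyl)methoxy]furan; 6 methyl 6-methylhept-5-en-2-ynoate
Product: 8 methyl 3-hydroxy-4-[(4-methoxyphenyl)methoxy]-2-(3-methylbut-2-en-1-yl)benzoate, via 7-oxanorbornadiene cycloadduct 7 (not isolated)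
Conditions: toluene (2 M), 90 °C, sealed tube; then pyridinium p-toluenesulfonate (10 mol %), CH2Cl2, 0 °C to rt
Reagents that add atoms: none
Why: The 3-alkoxy group raises the furan HOMO and puts its largest coefficient on C2, so the reaction is an asynchronous, polarised [4+2] cycloaddition in which C2 bonds first to the electrophilic β-carbon of the ynoate (the one carrying the prenyl chain) and C5 then closes onto the α-carbon; this intermolecular Diels–Alder closure forms both new bonds of ring B (C2'–C3' and C1'–C6') in the oxygen-bridged bicycle 7. The closest known reaction type is the cycloaddition of 3-alkoxyfurans with acetylenic esters followed by opening of the 7-oxanorbornadiene to an ortho-alkoxyphenol. Under weak acid the bridge C–O bond at the former furan C5 ionises, because that cation is a vinylogous oxocarbenium ion stabilised through the enol ether by the alkoxy oxygen, whereas ionisation at the other bridgehead would put charge next to the ester. Loss of the proton at the former C2 then aromatises ring B and leaves the bridge oxygen as the free 3'-hydroxyl beside the protected 4'-oxygen. The two bridgehead stereocentres of 7 form as a racemate and disappear on aromatisation, so nothing has to be controlled there. The selectivity needed is regiochemical (prenyl at C2', ester carbon at C1', free OH at C3'), and the same alkoxy group secures it twice, in the orientation of the cycloaddition and in the direction of bridge opening. The electron-rich prenyl alkene is no dienophile for an electron-rich furan, and aromatisation makes the otherwise reversible furan cycloaddition irreversible. The acid is kept weak and cold because stronger acid would add the new phenol to the neighbouring prenyl double bond.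

Step 4
Reactants: 8 methyl 3-hydroxy-4-[(4-methoxyphenyl)methoxy]-2-(3-methylbut-2-en-1-yl)benzoate
Product: 9 methyl 3-(methoxymethoxy)-4-[(4-methoxyphenyl)methoxy]-2-(3-methylbut-2-en-1-yl)benzoate
Conditions: MOMCl, iPr2NEt, CH2Cl2, 0 °C to 40 °C
Reagents that add atoms: chloromethyl methyl ether (MOMCl), COCCl
Why: O-alkylation of the phenol with a reactive α-chloro ether. Capping this hydroxyl first makes the next step safe, since a free phenol beside the prenyl group would be dehydrogenated towards a chromene by the quinone.

Step 5
Reactants: 9 methyl 3-(methoxymethoxy)-4-[(4-methoxyphenyl)methoxy]-2-(3-methylbut-2-en-1-yl)benzoate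
Product: 10 methyl 4-hydroxy-3-(methoxymethoxy)-2-(3-methylbut-2-en-1-yl)benzoate
Conditions: DDQ (1.3 equiv), CH2Cl2–pH 7 phosphate buffer (10:1), 0 °C to rt
Reagents that add atoms: none
Why: Oxidative cleavage of a 4-methoxybenzyl ether: hydride abstraction from the anisylic CH2 gives an oxocarbenium ion that water hydrolyses to the phenol and 4-methoxybenzaldehyde. The anisyl ring is the most electron-rich arene present because the other ring is a benzoate, and the buffer protects the acetal.

Step 6
Reactants: 10 methyl 4-hydroxy-3-(methoxymethoxy)-2-(3-methylbut-2-en-1-yl)benzoate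
Product: 11 methyl 3,4-bis(methoxymethoxy)-2-(3-methylbut-2-en-1-yl)benzoate
Conditions: MOMCl, iPr2NEt, CH2Cl2, 0 °C to rt
Reagents that add atoms: chloromethyl methyl ether (MOMCl), COCCl
Why: O-alkylation of an acidic, unhindered phenol para to the ester; both ring B oxygens now carry the same acid-labile group.

Step 7
Reactants: 11 methyl 3,4-bis(methoxymethoxy)-2-(3-methylbut-2-en-1-yl)benzoate
Product: 12 [3,4-bis(methoxymethoxy)-2-(3-methylbut-2-en-1-yl)phenyl]methanol
Conditions: LiAlH4, THF, 0 °C
Reagents that add atoms: none
Why: Hydride reduction of an ester to the primary alcohol; acetals and the isolated alkene are inert to LiAlH4.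

Step 8
Reactants: 12 [3,4-bis(methoxymethoxy)-2-(3-methylbut-2-en-1-yl)phenyl]methanol
Product: 13 3,4-bis(methoxymethoxy)-2-(3-methylbut-2-en-1-yl)benzaldehyde
Conditions: MnO2 (activated, excess), CH2Cl2, rt
Reagents that add atoms: none
Why: Selective oxidation of a benzylic alcohol on MnO2 under neutral conditions, which avoids acid-induced cyclisation of the alcohol onto the prenyl alkene and stops at the aldehyde.

Step 9
Reactants: 14 4-methylbenzene-1,3-diol (4-methylresorcinol)
Product: 15 1-(2,4-dihydroxy-5-methylphenyl)ethan-1-one
Conditions: AcOH, ZnCl2 (fused), 140 °C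
Reagents that add atoms: acetic acid, CC(=O)O
Why: Nencki-type Friedel–Crafts acylation of a resorcinol. The position para to one hydroxyl and ortho to the other is the most activated and least hindered; the position between the hydroxyls is crowded and the remaining one is meta to both.

Step 10
Reactants: 15 1-(2,4-dihydroxy-5-methylphenyl)ethan-1-one
Product: 16 1-[2-hydroxy-4-(methoxymethoxy)-5-methylphenyl]ethan-1-one
Conditions: MOMCl (1.1 equiv), K2CO3, acetone, 0 °C to rt
Reagents that add atoms: chloromethyl methyl ether (MOMCl), COCCl
Why: Selective O-alkylation: the 2-hydroxyl is held in a hydrogen bond to the acetyl carbonyl and is much less nucleophilic, so the 4-hydroxyl reacts and the phenol needed for ring C stays free.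

Step 11
Reactants: 13 3,4-bis(methoxymethoxy)-2-(3-methylbut-2-en-1-yl)benzaldehyde; 16 1-[2-hydroxy-4-(methoxymethoxy)-5-methylphenyl]ethan-1-one
Product: 17 (2E)-3-[3,4-bis(methoxymethoxy)-2-(3-methylbut-2-en-1-yl)phenyl]-1-[2-hydroxy-4-(methoxymethoxy)-5-methylphenyl]prop-2-en-1-one
Conditions: KOH (50 % aq.), EtOH, 0 °C to rt
Reagents that add atoms: none
Why: Claisen–Schmidt condensation of a methyl ketone with a non-enolisable aldehyde; elimination of water from the aldol gives the conjugated (E)-enone as the thermodynamic product, and all protecting groups are base-stable.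

Step 12
Reactants: 17 (2E)-3-[3,4-bis(methoxymethoxy)-2-(3-methylbut-2-en-1-yl)phenyl]-1-[2-hydroxy-4-(methoxymethoxy)-5-methylphenyl]prop-2-en-1-one
Product: 19 2-[3,4-bis(methoxymethoxy)-2-(3-methylbut-2-en-1-yl)phenyl]-3-hydroxy-7-(methoxymethoxy)-6-methyl-4H-chromen-4-one, via trans-dihydroflavonol 18 (not isolated)
Conditions: H2O2 (30 % aq.), NaOH (2 M aq.), MeOH–THF, 0 °C to rt
Reagents that add atoms: hydrogen peroxide, OO
Why: Algar–Flynn–Oyamada reaction: hydroperoxide oxidises the enone while the phenoxide closes 6-endo at the β-carbon, which is benzylic to the para-alkoxy ring B, giving dihydroflavonol 18 that excess alkaline peroxide dehydrogenates to the flavonol. With no substituent at C5 of ring A the six-membered closure is favoured over aurone formation, the electron-rich prenyl alkene is inert to the nucleophilic oxidant, and the two transient stereocentres of 18 are lost.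

Step 13
Reactants: 19 2-[3,4-bis(methoxymethoxy)-2-(3-methylbut-2-en-1-yl)phenyl]-3-hydroxy-7-(methoxymethoxy)-6-methyl-4H-chromen-4-one
Product: 20 3,7-dihydroxy-2-[3,4-dihydroxy-2-(3-methylbut-2-en-1-yl)phenyl]-6-methyl-4H-chromen-4-one
Conditions: HCl (1.25 M in MeOH), MeOH–THF, 0 °C to rt, argon
Reagents that add atoms: none
Why: Acid-catalysed acetal exchange: each methoxymethyl ether ionises to an oxocarbenium ion that methanol traps as dimethoxymethane, so no formaldehyde equivalent is left to alkylate the electron-rich C8 of ring A. Dilute HCl near room temperature is below the acidity needed to protonate the trisubstituted alkene, so the 3'-hydroxyl should not add to the prenyl group.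

## Compound list

1 | 3-bromofuran | Brc1ccoc1 | starting material
2 | (4-methoxyphenyl)methanol | COc1ccc(CO)cc1 | starting material
3 | 3-[(4-methoxyphenyl)methoxy]furan | COc1ccc(COc2ccoc2)cc1 | intermediate
4 | methyl propiolate | C#CC(=O)OC | starting material
5 | 1-bromo-3-methylbut-2-ene | CC(C)=CCBr | starting material
6 | methyl 6-methylhept-5-en-2-ynoate | COC(=O)C#CCC=C(C)C | intermediate
7 | methyl 5-[(4-methoxyphenyl)methoxy]-3-(3-methylbut-2-en-1-yl)-7-oxabicyclo[2.2.1]hepta-2,5-diene-2-carboxylate (racemate, not isolated) | COC(=O)C1=C(CC=C(C)C)C2OC1C=C2OCc1ccc(OC)cc1 | intermediate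
8 | methyl 3-hydroxy-4-[(4-methoxyphenyl)methoxy]-2-(3-methylbut-2-en-1-yl)benzoate | COC(=O)c1ccc(OCc2ccc(OC)cc2)c(O)c1CC=C(C)C | intermediate
9 | methyl 3-(methoxymethoxy)-4-[(4-methoxyphenyl)methoxy]-2-(3-methylbut-2-en-1-yl)benzoate | COC(=O)c1ccc(OCc2ccc(OC)cc2)c(OCOC)c1CC=C(C)C | intermediate
10 | methyl 4-hydroxy-3-(methoxymethoxy)-2-(3-methylbut-2-en-1-yl)benzoate | COC(=O)c1ccc(O)c(OCOC)c1CC=C(C)C | intermediate
11 | methyl 3,4-bis(methoxymethoxy)-2-(3-methylbut-2-en-1-yl)benzoate | COC(=O)c1ccc(OCOC)c(OCOC)c1CC=C(C)C | intermediate
12 | [3,4-bis(methoxymethoxy)-2-(3-methylbut-2-en-1-yl)phenyl]methanol | OCc1ccc(OCOC)c(OCOC)c1CC=C(C)C | intermediate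
13 | 3,4-bis(methoxymethoxy)-2-(3-methylbut-2-en-1-yl)benzaldehyde | O=Cc1ccc(OCOC)c(OCOC)c1CC=C(C)C | intermediate
14 | 4-methylbenzene-1,3-diol | Cc1ccc(O)cc1O | starting material
15 | 1-(2,4-dihydroxy-5-methylphenyl)ethan-1-one | CC(=O)c1cc(C)c(O)cc1O | intermediate
16 | 1-[2-hydroxy-4-(methoxymethoxy)-5-methylphenyl]ethan-1-one | CC(=O)c1cc(C)c(OCOC)cc1O | intermediate
17 | (2E)-3-[3,4-bis(methoxymethoxy)-2-(3-methylbut-2-en-1-yl)phenyl]-1-[2-hydroxy-4-(methoxymethoxy)-5-methylphenyl]prop-2-en-1-one | COCOc1cc(O)c(cc1C)C(=O)/C=C/c1ccc(OCOC)c(OCOC)c1CC=C(C)C | intermediate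
18 | (2R*,3R*)-2-[3,4-bis(methoxymethoxy)-2-(3-methylbut-2-en-1-yl)phenyl]-3-hydroxy-7-(methoxymethoxy)-6-methyl-2,3-dihydro-4H-chromen-4-one (racemic trans, one enantiomer drawn, not isolated) | COCOc1cc2O[C@H](c3ccc(OCOC)c(OCOC)c3CC=C(C)C)[C@@H](O)C(=O)c2cc1C | intermediate
19 | 2-[3,4-bis(methoxymethoxy)-2-(3-methylbut-2-en-1-yl)phenyl]-3-hydroxy-7-(methoxymethoxy)-6-methyl-4H-chromen-4-one | COCOc1cc2oc(-c3ccc(OCOC)c(OCOC)c3CC=C(C)C)c(O)c(=O)c2cc1C | intermediate
20 | 3,7-dihydroxy-2-[3,4-dihydroxy-2-(3-methylbut-2-en-1-yl)phenyl]-6-methyl-4H-chromen-4-one | CC(C)=CCc1c(-c2oc3cc(O)c(C)cc3c(=O)c2O)ccc(O)c1O | target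

## Step count and least certain steps

Total step count: 13. Longest linear sequence: 10 steps (steps 1, 3 to 8, 11 to 13, from 3-bromofuran).

**Step 3 (key step).**
- Risk: the cycloaddition may be too slow. The β-carbon of 6 carries an alkyl chain, which lowers the electrophilicity of the ynoate and crowds the bond that must form first. At the temperature needed, furan 3 may polymerise or add to 6 in an open-chain conjugate fashion without ring closure. A smaller risk is acid-induced addition of the freed phenol to the prenyl alkene during bridge opening.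
- Fallback (from 3 and 4, back at 8): introduce the prenyl group after ring B exists. Furan 3 reacts with unsubstituted methyl propiolate 4, the best-precedented partner for this cycloaddition and opening, to give methyl 3-hydroxy-4-[(4-methoxyphenyl)methoxy]benzoate F1. Its phenol is alkylated with 3-chloro-3-methylbut-1-yne (CuCl2·2H2O cat., DBU, MeCN, 0 °C) to methyl 4-[(4-methoxyphenyl)methoxy]-3-[(2-methylbut-3-yn-2-yl)oxy]benzoate F2. Semihydrogenation (H2, Pd/CaCO3 poisoned with Pb(OAc)2, quinoline) gives methyl 4-[(4-methoxyphenyl)methoxy]-3-[(2-methylbut-3-en-2-yl)oxy]benzoate F3. Heating (toluene, 110 °C) brings about an aromatic Claisen rearrangement to the only free ortho position, C2, with allylic transposition to a normal prenyl group, which gives 8.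

**Step 1.**
- Risk: coupling at the electron-rich furan 3-position may be sluggish, with loss of volatile 1 and acid- or air-induced decomposition of the enol-ether-like product during isolation.
- Fallback (from 2, back at 3): reverse the roles of the partners. Oxidative copper coupling of alcohol 2 with commercial potassium furan-3-yltrifluoroborate (Cu(OAc)2·H2O cat., 4-(dimethylamino)pyridine, O2, 4 Å molecular sieves, CH2Cl2, rt), in which the furan is the nucleophilic partner, gives 3 directly without any new compound (F0).

**Step 5.**
- Risk: hydride abstraction by DDQ from the doubly activated benzylic–allylic CH2 of the prenyl group, or slow oxidation because the ether oxygen is conjugated with the benzoate.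
- Fallback (from 8, back at 11): avoid the oxidant. Ether 8 is dealkylated with MgBr2·OEt2 and Me2S (CH2Cl2, rt), where magnesium held between the free 3-hydroxyl and the ether oxygen activates the benzylic C–O bond for attack by the sulfide. This gives methyl 3,4-dihydroxy-2-(3-methylbut-2-en-1-yl)benzoate F4. Double protection (MOMCl, iPr2NEt, CH2Cl2) then gives 11.

**Step 12.**
- Risk: five-membered closure at the α-carbon (aurone pathway), arrest at the dihydroflavonol stage, or peroxide degradation of the flavonol, because the ortho-prenyl group twists ring B and hinders the β-carbon.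
- Fallback (from 11 and 16, back at 19): build ring C by acyl transfer and oxidise C3 afterwards. Saponification of 11 (LiOH, THF–H2O) gives 3,4-bis(methoxymethoxy)-2-(3-methylbut-2-en-1-yl)benzoic acid F5. Esterification with 16 (EDC·HCl, DMAP, CH2Cl2) gives the aryl ester 2-acetyl-5-(methoxymethoxy)-4-methylphenyl 3,4-bis(methoxymethoxy)-2-(3-methylbut-2-en-1-yl)benzoate F6. Baker–Venkataraman rearrangement (KOtBu, THF, 0 °C to rt) gives the 1,3-diketone 1-[3,4-bis(methoxymethoxy)-2-(3-methylbut-2-en-1-yl)phenyl]-3-[2-hydroxy-4-(methoxymethoxy)-5-methylphenyl]propane-1,3-dione F7. Cyclodehydration (NaOAc, AcOH, 80 °C) gives the flavone 2-[3,4-bis(methoxymethoxy)-2-(3-methylbut-2-en-1-yl)phenyl]-7-(methoxymethoxy)-6-methyl-4H-chromen-4-one F8. Deprotonation at C3 (LDA, THF, −78 °C), trapping with B(OMe)3 and oxidation of the borate (H2O2, AcOH) gives 19.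

**Step 13.**
- Risk: acid-catalysed addition of the liberated 3'-hydroxyl to the prenyl double bond (chroman formation), or incomplete cleavage of the hindered 3'-O acetal.
- Fallback (from 8, back at 20): keep the oxygen next to the prenyl group capped by a group that is removed without acid. Phenol 8 is allylated (allyl bromide, K2CO3, acetone) to the allyl ether ester methyl 4-[(4-methoxyphenyl)methoxy]-2-(3-methylbut-2-en-1-yl)-3-(prop-2-en-1-yloxy)benzoate F9. Reduction (LiAlH4, THF, 0 °C) gives the benzylic alcohol [4-[(4-methoxyphenyl)methoxy]-2-(3-methylbut-2-en-1-yl)-3-(prop-2-en-1-yloxy)phenyl]methanol F10. Oxidation (MnO2, CH2Cl2) gives the aldehyde 4-[(4-methoxyphenyl)methoxy]-2-(3-methylbut-2-en-1-yl)-3-(prop-2-en-1-yloxy)benzaldehyde F11. Condensation with 16 (KOH, EtOH) gives the chalcone (2E)-1-[2-hydroxy-4-(methoxymethoxy)-5-methylphenyl]-3-[4-[(4-methoxyphenyl)methoxy]-2-(3-methylbut-2-en-1-yl)-3-(prop-2-en-1-yloxy)phenyl]prop-2-en-1-one F12. Oxidative cyclisation (H2O2, NaOH) gives the flavonol 3-hydroxy-7-(methoxymethoxy)-2-[4-[(4-methoxyphenyl)methoxy]-2-(3-methylbut-2-en-1-yl)-3-(prop-2-en-1-yloxy)phenyl]-6-methyl-4H-chromen-4-one F13. Methanolic HCl then removes the acetal and the 4-methoxybenzyl ether while O3' stays allylated, so no phenol is available next to the prenyl group. This gives 3,7-dihydroxy-2-[4-hydroxy-2-(3-methylbut-2-en-1-yl)-3-(prop-2-en-1-yloxy)phenyl]-6-methyl-4H-chromen-4-one F14. Neutral deallylation (Pd(PPh3)4 cat., morpholine, THF, rt) gives 20.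

## Further compounds

F1 | step 3 | methyl 3-hydroxy-4-[(4-methoxyphenyl)methoxy]benzoate | COC(=O)c1ccc(OCc2ccc(OC)cc2)c(O)c1
F2 | step 3 | methyl 4-[(4-methoxyphenyl)methoxy]-3-[(2-methylbut-3-yn-2-yl)oxy]benzoate | COC(=O)c1ccc(OCc2ccc(OC)cc2)c(OC(C)(C)C#C)c1
F3 | step 3 | methyl 4-[(4-methoxyphenyl)methoxy]-3-[(2-methylbut-3-en-2-yl)oxy]benzoate | COC(=O)c1ccc(OCc2ccc(OC)cc2)c(OC(C)(C)C=C)c1
F0 | step 1 | none | none
F4 | step 5 | methyl 3,4-dihydroxy-2-(3-methylbut-2-en-1-yl)benzoate | COC(=O)c1ccc(O)c(O)c1CC=C(C)C
F5 | step 12 | 3,4-bis(methoxymethoxy)-2-(3-methylbut-2-en-1-yl)benzoic acid | OC(=O)c1ccc(OCOC)c(OCOC)c1CC=C(C)C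
F6 | step 12 | 2-acetyl-5-(methoxymethoxy)-4-methylphenyl 3,4-bis(methoxymethoxy)-2-(3-methylbut-2-en-1-yl)benzoate | CC(=O)c1cc(C)c(OCOC)cc1OC(=O)c1ccc(OCOC)c(OCOC)c1CC=C(C)C
F7 | step 12 | 1-[3,4-bis(methoxymethoxy)-2-(3-methylbut-2-en-1-yl)phenyl]-3-[2-hydroxy-4-(methoxymethoxy)-5-methylphenyl]propane-1,3-dione | COCOc1cc(O)c(cc1C)C(=O)CC(=O)c1ccc(OCOC)c(OCOC)c1CC=C(C)C
F8 | step 12 | 2-[3,4-bis(methoxymethoxy)-2-(3-methylbut-2-en-1-yl)phenyl]-7-(methoxymethoxy)-6-methyl-4H-chromen-4-one | COCOc1cc2oc(-c3ccc(OCOC)c(OCOC)c3CC=C(C)C)cc(=O)c2cc1C
F9 | step 13 | methyl 4-[(4-methoxyphenyl)methoxy]-2-(3-methylbut-2-en-1-yl)-3-(prop-2-en-1-yloxy)benzoate | COC(=O)c1ccc(OCc2ccc(OC)cc2)c(OCC=C)c1CC=C(C)C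
F10 | step 13 | [4-[(4-methoxyphenyl)methoxy]-2-(3-methylbut-2-en-1-yl)-3-(prop-2-en-1-yloxy)phenyl]methanol | OCc1ccc(OCc2ccc(OC)cc2)c(OCC=C)c1CC=C(C)C
F11 | step 13 | 4-[(4-methoxyphenyl)methoxy]-2-(3-methylbut-2-en-1-yl)-3-(prop-2-en-1-yloxy)benzaldehyde | O=Cc1ccc(OCc2ccc(OC)cc2)c(OCC=C)c1CC=C(C)C
F12 | step 13 | (2E)-1-[2-hydroxy-4-(methoxymethoxy)-5-methylphenyl]-3-[4-[(4-methoxyphenyl)methoxy]-2-(3-methylbut-2-en-1-yl)-3-(prop-2-en-1-yloxy)phenyl]prop-2-en-1-one | COCOc1cc(O)c(cc1C)C(=O)/C=C/c1ccc(OCc2ccc(OC)cc2)c(OCC=C)c1CC=C(C)C
F13 | step 13 | 3-hydroxy-7-(methoxymethoxy)-2-[4-[(4-methoxyphenyl)methoxy]-2-(3-methylbut-2-en-1-yl)-3-(prop-2-en-1-yloxy)phenyl]-6-methyl-4H-chromen-4-one | COCOc1cc2oc(-c3ccc(OCc4ccc(OC)cc4)c(OCC=C)c3CC=C(C)C)c(O)c(=O)c2cc1C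
F14 | step 13 | 3,7-dihydroxy-2-[4-hydroxy-2-(3-methylbut-2-en-1-yl)-3-(prop-2-en-1-yloxy)phenyl]-6-methyl-4H-chromen-4-one | C=CCOc1c(O)ccc(-c2oc3cc(O)c(C)cc3c(=O)c2O)c1CC=C(C)C
A1 | alternative 1 | 2-{1-[3,4-bis(methoxymethoxy)-2-(3-methylbut-2-en-1-yl)phenyl]-2-oxoethoxy}-4-(methoxymethoxy)-5-methylbenzaldehyde | O=CC(Oc1cc(OCOC)c(C)cc1C=O)c1ccc(OCOC)c(OCOC)c1CC=C(C)C
A2 | alternative 1 | 2-[3,4-bis(methoxymethoxy)-2-(3-methylbut-2-en-1-yl)phenyl]-3-hydroxy-7-(methoxymethoxy)-6-methyl-2,3-dihydro-4H-chromen-4-one (mixture of diastereomers) | CC(C)=CCc1c(C2Oc3cc(OCOC)c(C)cc3C(=O)C2O)ccc(OCOC)c1OCOC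
A3 | alternative 2 | (3Z)-2,3-bis(tert-butyldimethylsilyloxy)-7-methylocta-1,3,6-triene | C=C(O[Si](C)(C)C(C)(C)C)/C(O[Si](C)(C)C(C)(C)C)=C/CC=C(C)C
A4 | alternative 2 | methyl 3,4-bis(tert-butyldimethylsilyloxy)-2-(3-methylbut-2-en-1-yl)benzoate | COC(=O)c1ccc(O[Si](C)(C)C(C)(C)C)c(O[Si](C)(C)C(C)(C)C)c1CC=C(C)C
A5 | alternative 3 | methyl (2Z)-3-[3,4-bis(methoxymethoxy)-2-(3-methylbut-2-en-1-yl)phenyl]-3-[2-bromo-5-(methoxymethoxy)-4-methylphenoxy]prop-2-enoate | COC(=O)/C=C(\Oc1cc(OCOC)c(C)cc1Br)c1ccc(OCOC)c(OCOC)c1CC=C(C)C
A6 | alternative 3 | 2-[3,4-bis(methoxymethoxy)-2-(3-methylbut-2-en-1-yl)phenyl]-7-(methoxymethoxy)-6-methyl-4H-chromen-4-one | CC(C)=CCc1c(-c2cc(=O)c3cc(C)c(OCOC)cc3o2)ccc(OCOC)c1OCOC
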